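**Assumption:** read from its descriptors, the target has a cis-fused hydroazulene core. The C1 methyl and H5 lie on one face (called β, the convex face), the C4 hydroxyl and the C6 ester oxygen on the other (α, concave), and the epoxide oxygen on β. In the numbering used below this is 1S,4R,5S,6R,8R,9S, and the route is designed for exactly this arrangement.

## The problem

Target 25 is a daucane: a cyclopentane (C1–C5) and a cycloheptane (C1, C5–C10) sharing the C1–C5 bond. C1 is quaternary (methyl), C4 carries isopropyl and a tertiary hydroxyl, C5 is the ring-fusion CH, C6 carries the 4-hydroxybenzoate, and C8/C9 form a trisubstituted epoxide with a methyl on C8. Six stereocentres have to be set (C1, C4, C5, C6, C8, C9). Only C1 is remote from any heteroatom and cannot be corrected later, so it must be set absolutely and early. Once the fusion is cis the bicycle is folded, and hydride at C6, the isopropyl nucleophile at C4 and the peracid at C8=C9 should all come from the convex β face, which gives the required configurations. C5 is the link in this relay and is epimerisable only while a carbonyl sits at C6 or C4. The fragile groups are the epoxide (acid, Lewis acid), the tertiary alcohol 1,3 to an ester (acyl transfer, and elimination at the ketone stage), the free phenol, and every β-oxygenated ketone on the way. The enabling feature is that C1 is bonded to both C5 and C10, while C5–C6–C7–C8–C9–C10 map onto a benzene ring carrying oxygen at C6 and methyl at C8, that is a 2-methoxy-4-methylphenyl group attached through C5. Inserting C1 as a carbene between C5 and C10 therefore makes the quaternary centre and both rings at once.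

## Retrosynthesis

**Phenol and epoxide (25 ⇐ 24 ⇐ 23).** The O–Si bond of the phenol ether and the two C–O bonds of the epoxide are cut first. The epoxide is the group least tolerant of the acid, oxidant and organometallic steps, so it is installed on alkene 23 immediately before the final desilylation. Precursor 23 has four stereocentres instead of six. The forward reaction must deliver oxygen to the convex face, anti to the C6 ester.

**Isopropyl group (23 ⇐ 22).** The C4–isopropyl bond is cut to give cyclopentanone 22. Carrying the isopropyl group through the ring-forming step instead would require a tertiary benzylic carbinol of defined configuration in an acyclic precursor, which is much harder to make than a secondary one. The forward addition needs a weakly basic nucleophile and convex-face attack; the seven-membered ring and the C6 ester block the other face.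

**Ester (22 ⇐ 21 ⇐ 20 ⇐ 16 + 19).** The C6–O acyl bond is cut before the C4 ketone is revealed. Introducing the final aroyl group on alcohol 16 lets it serve as the protecting group for O6 while the C4 silyl ether is removed and oxidised. A separate protection and deprotection of O6 is thereby avoided. Acid 19 comes from 4-hydroxybenzoic acid 17 by silylation, via the bis-silyl compound 18.

**Oxidation levels of the carbocycle (16 ⇐ 14 ⇐ 13 ⇐ 12).** No skeletal bond is cut here. The C2 carbonyl, which only served the carbenoid, is deleted (14 to 16, via tosylhydrazone 15). The C8=C9 alkene is derived from the C7–C10 diene of 13 by adding hydrogen at both diene termini. The C6 carbinol comes from the dienone carbonyl of 12. The order is dictated by selectivity: C6 is reduced while it is conjugated and C2 is not, the diene is removed before any intermediate that could rearrange through it, and C2 is deoxygenated when it is the only carbonyl left.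

**Ring-fusion hydrogen (12 ⇐ 11).** The C5–H bond and the O–methyl bond are cut, which recognises the C6 ketone of 12 as the methyl enol ether of cycloheptatriene 11. Protonation of the enol ether at C5 sets the ring fusion, and the silyloxy group on C4 is placed to shield the wrong face.

**Both rings and the quaternary centre (11 ⇐ 10 ⇐ 9).** The C1–C5 and C1–C10 bonds are cut, which takes the bicycle back through norcaradiene 10 to aryl diazoketone 9. Against disconnections that build one ring at a time, this one removes both rings, two skeletal bonds and the quaternary stereocentre in one step, and leaves an acyclic arene with a single stereocentre. A ketal at C4 would be the obvious mask, but a ketal oxygen four atoms from the carbenoid carbon invites five-membered oxonium ylide formation and a 1,2-shift. C4 is therefore carried as a bulky silyl ether of the secondary alcohol. Its configuration is then used three times: it directs the carbenoid to one arene face, it directs the C5 protonation, and it is finally erased at the ketone stage.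

**Diazoketone (9 ⇐ 8 ⇐ 7 ⇐ 6 ⇐ 5 ⇐ 4 ⇐ 1 + 2).** The C1–C2 bond is cut: acid chloride 8 acylates a two-carbon diazoalkane, which places the diazo group regiospecifically on the methyl-bearing carbon. Diazo transfer to the corresponding ethyl ketone would depend on regioselective enolisation away from the β-silyloxy side. Acid 7 comes from ester 6, and the C4 stereocentre of alcohol 5 from asymmetric hydrogenation of β-keto ester 4. Ester 4 is the two-carbon homologue of benzoic acid 1, obtained through Meldrum's acid 2 and acyl adduct 3.

## Roads not taken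

**Alternative 1: cationic ring expansion of an acorane.** The cut is the C1–C10 bond. In the forward step, formic acid or BF3·OEt2 ionises the tertiary alcohol of spirocycle A1, the allylic carbon C10 migrates from the spiro centre C5 to C1, and loss of a proton gives daucadiene A2. This is short and biomimetic, it delivers the whole carbon skeleton with the isopropyl group and the C8=C9 alkene in place, and it has no carbonyl to delete; in these respects it is better than the chosen plan. Its weakness for this target is that A2 has no oxygen at C4 or C6 and a tetrasubstituted C4=C5 alkene where the target has a cis ring-fusion hydrogen flanked by two carbinols. Installing O4, H5 and O6 with the right relative configuration, in the presence of a second trisubstituted alkene, would take a multistep and poorly selective sequence. The migration itself competes with elimination and with shift of the other spiro substituent, and A1 needs its own enantioselective synthesis. The chosen plan sets against this that both oxygens arrive in the starting arene at the right carbons and that every later stereocentre is relayed from C1.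

**Alternative 2: C–H insertion of a citronellol-derived carbenoid.** The cut is the C1–C5 bond. From (R)-citronellol A3 the α-diazo β-keto ester A4 is prepared, and Rh2(OAc)4 inserts its carbenoid into the tertiary C1–H bond with retention to give cyclopentanone A5. The absolute configuration of C1 comes from the chiral pool without ligand screening, and 1,5-insertion into tertiary C–H bonds is reliable; in certainty of stereocontrol this road is better. A5 also carries a ketone at C4 and a carboxyl carbon at C6, which matches the target's oxygenation. Its weakness is that only the five-membered ring is made. The seven-membered ring, with its trisubstituted alkene, still needs C7 and C8 to be added and a medium-ring closure, and the C4 ketone of A5 is part of a β-keto ester, towards which an isopropyl nucleophile acts mainly as a base. The chosen plan sets against the better C1 control that its key step closes both rings and forms two skeletal bonds, so far fewer C–C bond-forming steps follow it.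

**Alternative 3: intramolecular nitrile oxide cycloaddition.** The cuts are the C5–C6 bond and the O–C4 bond. NaOCl oxidises aldoxime A6 to nitrile oxide A7, which adds across the C4=C5 alkene of the cyclopentene and gives tricyclic isoxazoline A8. This closes the seven-membered ring and places the tertiary oxygen on C4, with the isopropyl group already there, cis to the new C5–C6 bond. The tether from C1 also forces the cis ring fusion. For the C4/C5/C6 array this is more direct than the oxidation and organometallic addition used here, and in that respect better. Its weak points are the closure of a seven-membered ring onto a hindered trisubstituted alkene in competition with dipole dimerisation, the separate asymmetric synthesis of the quaternary C1 in A6, the reductive N–O cleavage beside a trisubstituted alkene, and a C6 ketone that still has to be reduced selectively. The chosen plan sets against it a ring-forming step of well-precedented type that starts from a simple benzoic acid and creates C1 catalytically.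

Key step: step 6

## Route

Step 1
Reactants: 1 2-methoxy-4-methylbenzoic acid; 2 2,2-dimethyl-1,3-dioxane-4,6-dione (Meldrum's acid)
Product: 4 ethyl 3-(2-methoxy-4-methylphenyl)-3-oxopropanoate, via acyl Meldrum's acid 3 (not isolated)
Conditions: DCC, DMAP, CH2Cl2, 0 °C to rt; then EtOH, reflux
Reagents that add atoms: ethanol CCO
Why: Acylation of Meldrum's acid by the carbodiimide-activated acid, then ethanolysis with loss of acetone and CO2, is the standard two-carbon homologation of an aryl carboxylic acid to its β-keto ester.

Step 2
Reactants: 4 ethyl 3-(2-methoxy-4-methylphenyl)-3-oxopropanoate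
Product: 5 ethyl (3S)-3-hydroxy-3-(2-methoxy-4-methylphenyl)propanoate
Conditions: RuCl2[(R)-BINAP] (1 mol%), H2 (50 atm), EtOH, 50 °C
Reagents that add atoms: none
Why: Noyori asymmetric hydrogenation of a β-keto ester; chelation by the ester fixes the ketone on the divalent ruthenium centre, and the (R)-ligand should deliver hydride to the face that gives the (S)-carbinol (aryl outranks CH2CO2Et, hence S).

Step 3
Reactants: 5 ethyl (3S)-3-hydroxy-3-(2-methoxy-4-methylphenyl)propanoate
Product: 6 ethyl (3S)-3-[(tert-butyldimethylsilyl)oxy]-3-(2-methoxy-4-methylphenyl)propanoate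
Conditions: TBSCl, imidazole, DMF, rt
Reagents that add atoms: tert-butyldimethylsilyl chloride CC(C)(C)[Si](C)(C)Cl
Why: Standard silylation of a secondary benzylic alcohol; the bulky, weakly basic silyl ether oxygen is chosen so that it does not trap the carbenoid in step 6 and can later shield one face of C5.

Step 4
Reactants: 6 ethyl (3S)-3-[(tert-butyldimethylsilyl)oxy]-3-(2-methoxy-4-methylphenyl)propanoate
Product: 7 (3S)-3-[(tert-butyldimethylsilyl)oxy]-3-(2-methoxy-4-methylphenyl)propanoic acid
Conditions: LiOH, THF/MeOH/H2O, 0 °C to rt; then cold 1 M HCl to pH 4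
Reagents that add atoms: lithium hydroxide [Li+].[OH-]
Why: Saponification; β-silyloxy esters tolerate LiOH at room temperature because silyloxide is a poor leaving group for E1cB elimination, and brief cold acidification leaves the silyl ether intact.

Step 5
Reactants: 7 (3S)-3-[(tert-butyldimethylsilyl)oxy]-3-(2-methoxy-4-methylphenyl)propanoic acid
Product: 9 (5S)-5-[(tert-butyldimethylsilyl)oxy]-2-diazo-5-(2-methoxy-4-methylphenyl)pentan-3-one, via acid chloride 8 (not isolated)
Conditions: (COCl)2, cat. DMF, CH2Cl2, 0 °C; evaporate; CH3CHN2 (3 equiv, freshly made from N-ethyl-N-nitrosourea and aq. KOH), Et2O, −20 to 0 °C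
Reagents that add atoms: diazoethane CC=[N+]=[N-]
Why: C-acylation of a diazoalkane by an acid chloride (the first stage of an Arndt–Eistert sequence), with excess diazoethane taking up the HCl; this puts the diazo group regiospecifically on the methyl-bearing carbon that becomes C1.

Step 6
Reactants: 9 (5S)-5-[(tert-butyldimethylsilyl)oxy]-2-diazo-5-(2-methoxy-4-methylphenyl)pentan-3-one
Product: 11 (3S,8aS)-3-[(tert-butyldimethylsilyl)oxy]-4-methoxy-6,8a-dimethyl-3,8a-dihydroazulen-1(2H)-one (cycloheptatriene form; C2 ketone; C4 silyl ether; C6 methyl enol ether), via norcaradiene 10 (not isolated)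
Conditions: [Cu(MeCN)4]PF6 (5 mol%), 2,2'-(propane-2,2-diyl)bis[(4R)-4-phenyl-4,5-dihydrooxazole] (6 mol%), CH2Cl2, 40 °C, slow addition of 9
Reagents that add atoms: none
Why: Monovalent copper bound to the bis(oxazoline) expels N2 from 9 to give an electrophilic carbenoid at C1, which cyclopropanates the C5–C10 bond of the arene to norcaradiene 10; thermally allowed disrotatory 6π electrocyclic opening of 10 then breaks C5–C10 and gives cycloheptatriene 11. The closest known reaction type is the enantioselective intramolecular Buchner reaction of 2-diazo-5-arylpentan-3-ones under copper bis(oxazoline) catalysis. The five-membered ring closes in the cyclopropanation, by C1–C5 bond formation at the ipso carbon through the three-atom tether C2–C3–C4; the seven-membered ring arises by ring expansion, C1–C10 being formed in the same cyclopropanation and the six-membered ring opened to seven when C5–C10 breaks. C1 is the only new stereocentre: allylic 1,3-strain with the ortho methoxy group holds the C4–H bond in the arene plane, so the tether approaches the face opposite the silyloxy group and the C1 methyl ends up trans to it, and the ligand enantiomer is meant to reinforce this substrate bias. Site selectivity between the two ortho bonds is needed and comes from the methoxy group, which makes the C5–C6 bond fully substituted and leaves C5–C10 as the accessible one. Chemoselectivity against oxonium ylide formation comes from the bulky silyl ether (the reason no ketal is used at C4), and against aromatic substitution from C10 being meta to the methoxy group.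

Step 7
Reactants: 11 (3S,8aS)-3-[(tert-butyldimethylsilyl)oxy]-4-methoxy-6,8a-dimethyl-3,8a-dihydroazulen-1(2H)-one
Product: 12 (3S,3aR,8aS)-3-[(tert-butyldimethylsilyl)oxy]-6,8a-dimethyl-2,3,3a,8a-tetrahydroazulene-1,4-dione (cis-fused; C6 dienone with C7=C8 and C9=C10; H5 on the face of the C1 methyl)
Conditions: oxalic acid, THF/H2O, 0 °C
Reagents that add atoms: water O
Why: Enol ether hydrolysis: protonation at C5 gives a methoxy-stabilised dienyl cation, water adds at C6 and methanol is lost. The proton should arrive on the β face, opposite the C4 silyloxy group, giving the cis fusion; this should also be the thermodynamic outcome, because the flattened dienone ring cannot supply the large fusion torsion that a trans-fused cyclopentane needs.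

Step 8
Reactants: 12 (3S,3aR,8aS)-3-[(tert-butyldimethylsilyl)oxy]-6,8a-dimethyl-2,3,3a,8a-tetrahydroazulene-1,4-dione
Product: 13 (3S,3aS,4R,8aS)-3-[(tert-butyldimethylsilyl)oxy]-4-hydroxy-6,8a-dimethyl-3,3a,4,8a-tetrahydroazulen-1(2H)-one (6α-dienol; C2 ketone retained)
Conditions: NaBH4 (1.0 equiv), CeCl3·7H2O, MeOH, −78 °C
Reagents that add atoms: none
Why: Luche reduction: 1,2-selective, and a conjugated ketone is reduced in preference to an isolated cyclopentanone flanked by a quaternary carbon. Hydride should approach C6 from the convex β face, away from the cyclopentane and its silyloxy group, which sets the 6α-hydroxyl and at the same time freezes C5.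

Step 9
Reactants: 13 (3S,3aS,4R,8aS)-3-[(tert-butyldimethylsilyl)oxy]-4-hydroxy-6,8a-dimethyl-3,3a,4,8a-tetrahydroazulen-1(2H)-one
Product: 14 (3S,3aS,4R,8aS)-3-[(tert-butyldimethylsilyl)oxy]-4-hydroxy-6,8a-dimethyl-3,3a,4,5,8,8a-hexahydroazulen-1(2H)-one (C8=C9 alkene only)
Conditions: (η6-naphthalene)Cr(CO)3 (10 mol%), H2 (50 atm), THF, 45 °C
Reagents that add atoms: none
Why: 1,4-Hydrogenation of a cisoid 1,3-diene on a Cr(CO)3 fragment: both hydrogens go to the termini C7 and C10 of the η4-bound diene and the central C8=C9 alkene is left; isolated ketones, alcohols and silyl ethers are not touched.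

Step 10
Reactants: 14 (3S,3aS,4R,8aS)-3-[(tert-butyldimethylsilyl)oxy]-4-hydroxy-6,8a-dimethyl-3,3a,4,5,8,8a-hexahydroazulen-1(2H)-one
Product: 16 (3S,3aS,4R,8aS)-3-[(tert-butyldimethylsilyl)oxy]-6,8a-dimethyl-1,2,3,3a,4,5,8,8a-octahydroazulen-4-ol (C2 now CH2), via C2 tosylhydrazone 15 (not isolated)
Conditions: TsNHNH2, EtOH, 60 °C; evaporate; catecholborane (3 equiv), CHCl3, 0 °C; then NaOAc·3H2O, reflux
Reagents that add atoms: none
Why: Ketone deoxygenation through the tosylhydrazone (Caglioti-type reduction with catecholborane): hydride adds to C=N, acetate induces loss of sulfinate, and the alkyldiazene expels N2 to leave CH2. C2 is the only carbonyl at this stage, the diene is gone so no allyl-type rearrangement can intervene, and the free hydroxyl only consumes one equivalent of borane.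

Step 11
Reactants: 17 4-hydroxybenzoic acid
Product: 19 4-[(triisopropylsilyl)oxy]benzoic acid, via bis-silyl compound 18 (not isolated)
Conditions: TIPSCl (2.2 equiv), imidazole, DMF, rt; then K2CO3, MeOH/THF/H2O, 0 °C; then 1 M HCl
Reagents that add atoms: triisopropylsilyl chloride CC(C)[Si](Cl)(C(C)C)C(C)C
Why: Exhaustive silylation followed by selective hydrolysis of the much more labile silyl ester; the aryl triisopropylsilyl ether is chosen because it should survive HF in acetonitrile, the periodinane oxidation and the organocerium step.

Step 12
Reactants: 16 (3S,3aS,4R,8aS)-3-[(tert-butyldimethylsilyl)oxy]-6,8a-dimethyl-1,2,3,3a,4,5,8,8a-octahydroazulen-4-ol; 19 4-[(triisopropylsilyl)oxy]benzoic acid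
Product: 20 the O6 ester of 16 with 19 (C4 α-silyl ether; C6 α-aroyloxy; C8=C9)
Conditions: EDC·HCl, DMAP, CH2Cl2, rt to 40 °C
Reagents that add atoms: none
Why: Steglich esterification of the only free hydroxyl; the aroyl group is the final ester and also protects O6 through steps 13 to 15.

Step 13
Reactants: 20 the O6 ester of 16 with 19
Product: 21 the C4 alcohol (4α-hydroxy; C6 α-aroyloxy; aryl silyl ether intact)
Conditions: 48% aq. HF, MeCN, 0 °C to rt
Reagents that add atoms: none
Why: Acidic fluoride cleavage of a secondary alkyl silyl ether; aryl silyl ethers are base-labile but markedly more stable to HF in acetonitrile, so the phenol stays protected, and 1,3-acyl migration from O6 to O4 is slow under acid.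

Step 14
Reactants: 21 the C4 alcohol
Product: 22 the C4 ketone (cis-fused cyclopentanone; C6 α-aroyloxy; C8=C9)
Conditions: Dess–Martin periodinane, NaHCO3, CH2Cl2, 0 °C to rt
Reagents that add atoms: none
Why: Dess–Martin oxidation under buffered, non-basic conditions, so that the β-aroyloxy ketone is not exposed to base; C5 is now α to a cyclopentanone, where the cis fusion is the stable arrangement.

Step 15
Reactants: 22 the C4 ketone
Product: 23 (1S,4R,5S,6R)-4-hydroxydauc-8-en-6-yl 4-[(triisopropylsilyl)oxy]benzoate (isopropyl β and hydroxyl α at C4)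
Conditions: iPrMgCl, anhydrous CeCl3, THF, −78 °C
Reagents that add atoms: isopropylmagnesium chloride CC(C)[Mg]Cl
Why: 1,2-Addition of the weakly basic organocerium reagent iPrCeCl2 to an enolisable ketone; at −78 °C the ketone should react far faster than the hindered, electron-rich aryl ester. Attack from the convex β face (the concave face is closed by the seven-membered ring and the C6 ester) puts the isopropyl group on the side of the C1 methyl and the hydroxyl on the α face.

Step 16
Reactants: 23 (1S,4R,5S,6R)-4-hydroxydauc-8-en-6-yl 4-[(triisopropylsilyl)oxy]benzoate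
Product: 24 (1S,4R,5S,6R,8R,9S)-8,9-epoxy-4-hydroxydaucan-6-yl 4-[(triisopropylsilyl)oxy]benzoate (epoxide oxygen β)
Conditions: mCPBA, NaHCO3, CH2Cl2, 0 °C
Reagents that add atoms: 3-chloroperoxybenzoic acid OOC(=O)c1cccc(Cl)c1
Why: Prilezhaev epoxidation of the only alkene; the peracid should take the convex β face, anti to the C6 ester, and the buffer protects the acid-sensitive trisubstituted epoxide.

Step 17
Reactants: 24 (1S,4R,5S,6R,8R,9S)-8,9-epoxy-4-hydroxydaucan-6-yl 4-[(triisopropylsilyl)oxy]benzoate
Product: 25 (1S,4R,5S,6R,8R,9S)-8,9-epoxy-4-hydroxydaucan-6-yl 4-hydroxybenzoate (target)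
Conditions: Bu4NF, AcOH, THF, 0 °C
Reagents that add atoms: none
Why: Fluoride cleavage of an aryl silyl ether, buffered with acetic acid so that the phenoxide is protonated at once and neither the ester nor the epoxide meets a basic nucleophile.

## Compound list

1 | 2-methoxy-4-methylbenzoic acid | COc1cc(C)ccc1C(=O)O | starting material
2 | 2,2-dimethyl-1,3-dioxane-4,6-dione (Meldrum's acid) | CC1(C)OC(=O)CC(=O)O1 | starting material
3 | 5-[hydroxy(2-methoxy-4-methylphenyl)methylidene]-2,2-dimethyl-1,3-dioxane-4,6-dione | COc1cc(C)ccc1C(O)=C1C(=O)OC(C)(C)OC1=O | intermediate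
4 | ethyl 3-(2-methoxy-4-methylphenyl)-3-oxopropanoate | CCOC(=O)CC(=O)c1ccc(C)cc1OC | intermediate
5 | ethyl (3S)-3-hydroxy-3-(2-methoxy-4-methylphenyl)propanoate | CCOC(=O)C[C@H](O)c1ccc(C)cc1OC | intermediate
6 | ethyl (3S)-3-[(tert-butyldimethylsilyl)oxy]-3-(2-methoxy-4-methylphenyl)propanoate | CCOC(=O)C[C@H](O[Si](C)(C)C(C)(C)C)c1ccc(C)cc1OC | intermediate
7 | (3S)-3-[(tert-butyldimethylsilyl)oxy]-3-(2-methoxy-4-methylphenyl)propanoic acid | OC(=O)C[C@H](O[Si](C)(C)C(C)(C)C)c1ccc(C)cc1OC | intermediate
8 | (3S)-3-[(tert-butyldimethylsilyl)oxy]-3-(2-methoxy-4-methylphenyl)propanoyl chloride | ClC(=O)C[C@H](O[Si](C)(C)C(C)(C)C)c1ccc(C)cc1OC | intermediate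
9 | (5S)-5-[(tert-butyldimethylsilyl)oxy]-2-diazo-5-(2-methoxy-4-methylphenyl)pentan-3-one | CC(=[N+]=[N-])C(=O)C[C@H](O[Si](C)(C)C(C)(C)C)c1ccc(C)cc1OC | intermediate
10 | norcaradiene tautomer of 11 (cyclopropane C1–C5–C10; diene C6=C7, C8=C9) | CC(C)(C)[Si](C)(C)O[C@H]1CC(=O)[C@@]2(C)[C@@H]3C=C(C)C=C(OC)[C@]123 | intermediate
11 | (3S,8aS)-3-[(tert-butyldimethylsilyl)oxy]-4-methoxy-6,8a-dimethyl-3,8a-dihydroazulen-1(2H)-one | CC(C)(C)[Si](C)(C)O[C@H]1CC(=O)[C@@]2(C)C=CC(C)=CC(OC)=C12 | intermediate
12 | (3S,3aR,8aS)-3-[(tert-butyldimethylsilyl)oxy]-6,8a-dimethyl-2,3,3a,8a-tetrahydroazulene-1,4-dione | CC(C)(C)[Si](C)(C)O[C@H]1CC(=O)[C@@]2(C)C=CC(C)=CC(=O)[C@@H]12 | intermediate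
13 | (3S,3aS,4R,8aS)-3-[(tert-butyldimethylsilyl)oxy]-4-hydroxy-6,8a-dimethyl-3,3a,4,8a-tetrahydroazulen-1(2H)-one | CC(C)(C)[Si](C)(C)O[C@H]1CC(=O)[C@@]2(C)C=CC(C)=C[C@@H](O)[C@@H]12 | intermediate
14 | (3S,3aS,4R,8aS)-3-[(tert-butyldimethylsilyl)oxy]-4-hydroxy-6,8a-dimethyl-3,3a,4,5,8,8a-hexahydroazulen-1(2H)-one | CC(C)(C)[Si](C)(C)O[C@H]1CC(=O)[C@@]2(C)CC=C(C)C[C@@H](O)[C@@H]12 | intermediate
15 | 4-methylbenzenesulfonylhydrazone of 14 at C2 | CC(C)(C)[Si](C)(C)O[C@H]1CC(=NNS(=O)(=O)c3ccc(C)cc3)[C@@]2(C)CC=C(C)C[C@@H](O)[C@@H]12 | intermediate
16 | (3S,3aS,4R,8aS)-3-[(tert-butyldimethylsilyl)oxy]-6,8a-dimethyl-1,2,3,3a,4,5,8,8a-octahydroazulen-4-ol | CC(C)(C)[Si](C)(C)O[C@H]1CC[C@@]2(C)CC=C(C)C[C@@H](O)[C@@H]12 | intermediate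
17 | 4-hydroxybenzoic acid | OC(=O)c1ccc(O)cc1 | starting material
18 | triisopropylsilyl 4-[(triisopropylsilyl)oxy]benzoate | CC(C)[Si](Oc1ccc(cc1)C(=O)O[Si](C(C)C)(C(C)C)C(C)C)(C(C)C)C(C)C | intermediate
19 | 4-[(triisopropylsilyl)oxy]benzoic acid | CC(C)[Si](Oc1ccc(cc1)C(=O)O)(C(C)C)C(C)C | intermediate
20 | O6 ester of 16 with 19 (4α-silyloxy, 6α-aroyloxy, cis-fused, C8=C9) | CC(C)(C)[Si](C)(C)O[C@H]1CC[C@@]2(C)CC=C(C)C[C@@H](OC(=O)c3ccc(O[Si](C(C)C)(C(C)C)C(C)C)cc3)[C@@H]12 | intermediate
21 | C4 alcohol from 20 (4α-hydroxy, 6α-aroyloxy) | O[C@H]1CC[C@@]2(C)CC=C(C)C[C@@H](OC(=O)c3ccc(O[Si](C(C)C)(C(C)C)C(C)C)cc3)[C@@H]12 | intermediate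
22 | C4 ketone from 21 (cis-fused cyclopentanone, 6α-aroyloxy) | O=C1CC[C@@]2(C)CC=C(C)C[C@@H](OC(=O)c3ccc(O[Si](C(C)C)(C(C)C)C(C)C)cc3)[C@@H]12 | intermediate
23 | (1S,4R,5S,6R)-4-hydroxydauc-8-en-6-yl 4-[(triisopropylsilyl)oxy]benzoate | CC(C)[C@]1(O)CC[C@@]2(C)CC=C(C)C[C@@H](OC(=O)c3ccc(O[Si](C(C)C)(C(C)C)C(C)C)cc3)[C@H]21 | intermediate
24 | (1S,4R,5S,6R,8R,9S)-8,9-epoxy-4-hydroxydaucan-6-yl 4-[(triisopropylsilyl)oxy]benzoate | CC(C)[C@]1(O)CC[C@@]2(C)C[C@@H]3O[C@]3(C)C[C@@H](OC(=O)c3ccc(O[Si](C(C)C)(C(C)C)C(C)C)cc3)[C@H]21 | intermediate
25 | (1S,4R,5S,6R,8R,9S)-8,9-epoxy-4-hydroxydaucan-6-yl 4-hydroxybenzoate | CC(C)[C@]1(O)CC[C@@]2(C)C[C@@H]3O[C@]3(C)C[C@@H](OC(=O)c3ccc(O)cc3)[C@H]21 | target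

## Step count and least certain steps

Total: 17 steps. Longest linear sequence: 16 steps (steps 1–10 and 12–17); step 11 is a one-step side branch.

**Step 6 (key step).** The carbenoid may be diverted before it reaches the C5–C10 bond: by capture at the silyl ether oxygen, by a 1,2-hydride shift from the methyl group, by aromatic substitution at C10 or by addition across the methoxy-bearing bond. A mismatched pairing of ligand and C4 centre would also erode the diastereoselectivity at C1; in that case the antipodal ligand is the first change. Fallback: ligand control is given up, and 9 is cyclised with the achiral dirhodium tetraacetate Rh2(OAc)4 in CH2Cl2, the classical catalyst class for this arene cyclopropanation, so that the C4 silyloxy centre alone directs the carbenoid. This sets out from 9, returns at 11 and creates no new compound (F0).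

**Step 8.** Poor facial selectivity of hydride delivery at C6 (approach from the concave face) is the main danger; partial reduction at C2 is the second. Fallback: reduction of 12 then gives the 6β-dienol F1, which is taken through the conditions of steps 9 and 10 (ketone F2, tosylhydrazone F3, alcohol F4). F4 is esterified with acid 19 under Mitsunobu conditions (PPh3, DIAD, toluene), which inverts C6 and rejoins the route at 20.

**Step 9.** Isomerisation instead of hydrogen addition is possible: the carbinol C–H at C6 is allylic to a diene terminus, and a 1,5-hydrogen shift on chromium would convert the dienol into a ketone and erase C6. Slow turnover with this trisubstituted ring diene is the other risk. Fallback: from dienone 12, conjugate 1,6-reduction with [(Ph3P)CuH]6 (hydride to the unsubstituted C10, then kinetic protonation at C7) gives the β,γ-unsaturated dione F5. L-Selectride at −78 °C then reduces the C6 carbonyl from the convex face, C2 being shielded by the quaternary C1, and the route is rejoined at 14.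

**Step 15.** Loss of the aroyloxy group by E1cB elimination through the C5 enolate, attack of the reagent at the ester, or acyl transfer to the new tertiary alkoxide may compete with addition. Fallback: from 16, silylation (TIPSOTf, 2,6-lutidine) gives the bis-silyl ether F6, and CSA in MeOH removes the more labile tert-butyldimethylsilyl group to give alcohol F7. Dess–Martin oxidation gives ketone F8, iPrMgCl with CeCl3 gives tertiary alcohol F9, and Bu4NF gives diol F10. Acylation of F10 with 19 (EDC·HCl, DMAP) occurs only at the secondary C6 hydroxyl and returns to the route at 23.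

**Step 16.** Poor facial selectivity of the peracid is the risk, for instance delivery to the α face guided by the C4 hydroxyl. Fallback: from 23, NBS in aqueous THF forms the bromonium ion on the face the peracid would have taken, and water opens it at the tertiary C8 from the β face to give bromohydrin F11 (8β-hydroxy, 9α-bromo). DBU in CH2Cl2 then closes the epoxide on the β face with inversion at C9 and returns to the route at 24.

## Further compounds

F0 | step 6 | none | none
F1 | step 8 | 6β-epimer of dienol 13 | CC(C)(C)[Si](C)(C)O[C@H]1CC(=O)[C@@]2(C)C=CC(C)=C[C@H](O)[C@@H]12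
F2 | step 8 | 6β-epimer of ketone 14 | CC(C)(C)[Si](C)(C)O[C@H]1CC(=O)[C@@]2(C)CC=C(C)C[C@H](O)[C@@H]12
F3 | step 8 | C2 tosylhydrazone of F2 | CC(C)(C)[Si](C)(C)O[C@H]1CC(=NNS(=O)(=O)c3ccc(C)cc3)[C@@]2(C)CC=C(C)C[C@H](O)[C@@H]12
F4 | step 8 | 6β-epimer of alcohol 16 | CC(C)(C)[Si](C)(C)O[C@H]1CC[C@@]2(C)CC=C(C)C[C@H](O)[C@@H]12
F5 | step 9 | (3S,3aR,8aS)-3-[(tert-butyldimethylsilyl)oxy]-6,8a-dimethyl-2,3,3a,5,8,8a-hexahydroazulene-1,4-dione | CC(C)(C)[Si](C)(C)O[C@H]1CC(=O)[C@@]2(C)CC=C(C)CC(=O)[C@@H]12
F6 | step 15 | 4α-(tert-butyldimethylsilyloxy)-6α-(triisopropylsilyloxy) bis-silyl ether of the cis-fused dauc-8-ene-4,6-diol core | CC(C)(C)[Si](C)(C)O[C@H]1CC[C@@]2(C)CC=C(C)C[C@@H](O[Si](C(C)C)(C(C)C)C(C)C)[C@@H]12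
F7 | step 15 | 4α-alcohol with 6α-(triisopropylsilyloxy) group | O[C@H]1CC[C@@]2(C)CC=C(C)C[C@@H](O[Si](C(C)C)(C(C)C)C(C)C)[C@@H]12
F8 | step 15 | C4 ketone with 6α-(triisopropylsilyloxy) group | O=C1CC[C@@]2(C)CC=C(C)C[C@@H](O[Si](C(C)C)(C(C)C)C(C)C)[C@@H]12
F9 | step 15 | (1S,4R,5S,6R)-6-(triisopropylsilyloxy)dauc-8-en-4-ol | CC(C)[C@]1(O)CC[C@@]2(C)CC=C(C)C[C@@H](O[Si](C(C)C)(C(C)C)C(C)C)[C@H]21
F10 | step 15 | (1S,4R,5S,6R)-dauc-8-ene-4,6-diol | CC(C)[C@]1(O)CC[C@@]2(C)CC=C(C)C[C@@H](O)[C@H]21
F11 | step 16 | 9α-bromo-4α,8β-dihydroxydaucan-6α-yl 4-[(triisopropylsilyl)oxy]benzoate | CC(C)[C@]1(O)CC[C@@]2(C)C[C@@H](Br)[C@](C)(O)C[C@@H](OC(=O)c3ccc(O[Si](C(C)C)(C(C)C)C(C)C)cc3)[C@H]21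
A1 | alternative 1 | 1,8-dimethyl-4-(propan-2-yl)spiro[4.5]dec-7-en-1-ol (configuration not fixed here) | CC(C)C1CCC(C)(O)C12CCC(C)=CC2
A2 | alternative 1 | dauca-4,8-diene | CC(C)C1=C2CCC(C)=CC[C@]2(C)CC1
A3 | alternative 2 | (R)-citronellol | CC(C)=CCC[C@@H](C)CCO
A4 | alternative 2 | methyl (6R)-8-[(tert-butyldimethylsilyl)oxy]-2-diazo-6-methyl-3-oxooctanoate | COC(=O)C(=[N+]=[N-])C(=O)CC[C@@H](C)CCO[Si](C)(C)C(C)(C)C
A5 | alternative 2 | methyl 2-methyl-5-oxo-2-[2-(tert-butyldimethylsilyloxy)ethyl]cyclopentane-1-carboxylate | COC(=O)[C@H]1C(=O)CC[C@@]1(C)CCO[Si](C)(C)C(C)(C)C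
A6 | alternative 3 | aldoxime of the cyclopentene aldehyde (C4=C5 alkene, C1 side chain C10–C6) | CC(C)C1=C[C@](C)(C/C=C(/C)CC=NO)CC1
A7 | alternative 3 | nitrile oxide from A6 | CC(C)C1=C[C@](C)(C/C=C(/C)CC#[N+][O-])CC1
A8 | alternative 3 | tricyclic isoxazoline spanning C4, C5 and C6 | CC(C)[C@@]12CC[C@@]3(C)CC=C(C)CC(=NO1)[C@@H]23
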